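## The problem

Target 20 is an isoflavone: a 4H-chromen-4-one (ring A fused to the pyranone ring C) that carries ring B on C3. It has no stereocentre, so nothing needs to be controlled in the final structure; the epoxide carbons of 15 and the enolisable carbon of 16–18 are the only stereogenic centres on the way, and all are erased. The difficulty lies in ring A, where every carbon is a ring-fusion atom or bears oxygen: O1 on C8a, hydroxyls on C8, C7 and C5, and a methyl ether on C6. Ring B adds one hydroxyl (C3') beside two methyl ethers, so three methyl ethers must be kept apart from four phenols throughout. The two oxygens ortho to the C4a–C4 bond, the future O1 and the future 5-OH, differ only in their neighbours (8-OH against 6-OMe). If ring C closes through the wrong one, the 5,6,7-trihydroxy-8-methoxy isomer results, and hot acid can interconvert the two (Wessely–Moser rearrangement). The free 5,8-hydroquinone and 7,8-catechol units are oxidised to quinones by air in base, and the pyranone ring is opened by strong base, so the phenols should be released last, under neutral reducing conditions. The key step is possible because C3 carries both ring B and the C4 aroyl carbon while C2 is a formyl-level carbon, which is the pattern of a chalcone whose aroyl group has moved from the α- to the β-carbon.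

## Retrosynthesis

**20 ⇒ 19.** The four O–benzyl bonds (5-, 7-, 8- and 3'-O) are cut. Benzyl is preferred to methyl, which would require selective cleavage of four ethers out of seven, and to silyl or acyl groups, which would not survive the aldol condensation and the alkaline peroxide. Compound 19 is a stable, fully etherified isoflavone. The forward step must remove benzyl without reducing C2=C3 or touching the methyl ethers.

**19 ⇒ 16 (through 17 and 18).** The O1–C2 bond of ring C is cut, with C2 kept at the aldehyde level. This exposes the α-formyl deoxybenzoin 16, in which every carbon is in place. Closing ring C is only safe if the oxygen that becomes O1 is the sole free hydroxyl at that moment. A precursor with benzyl ethers on both ortho oxygens would lose both on hydrogenolysis and could close through either. In 16 the future O1 therefore carries an allyl ether and the future 5-oxygen a benzyl ether. The forward step must remove allyl with zerovalent palladium in the presence of four benzyl ethers and a β-ketoaldehyde; phenol 17 then closes to hemiacetal 18 and loses water.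

**16 ⇒ 15 (key step).** The bond between the carbon bearing ring B and the aroyl carbon (the future C3–C4 bond) is cut, and the aroyl group is returned to the neighbouring carbon as the ketone of a trans α,β-epoxy ketone. The neighbouring cuts are weaker here. Cutting C3–C1' needs a 3-halochromone and a ring B organometallic. Cutting at C2 needs a deoxybenzoin, made by acylating the pentaoxygenated ring under Lewis acids that strip benzyl ethers. The epoxide 15 comes from two simple aromatic halves. The forward step must open the epoxide at the benzylic carbon and migrate acyl, not hydride.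

**15 ⇒ 14 ⇒ 11 + 13.** The epoxide oxygen is removed (alkaline H2O2 forward), and the Cα=Cβ bond of chalcone 14 is cut by a Claisen–Schmidt disconnection. This divides the skeleton into acetophenone 11 (ring A with C4 and C3... the acetyl carbons) and aldehyde 13 (ring B with the future C2). All phenols must be capped, because a free ortho hydroxyl would give a flavanone or aurone under these basic conditions.

**13 ⇒ 12.** One O–benzyl bond is cut. Aldehyde 12 is commercial and already has the complete ring B pattern, with the 3-hydroxyl distinguished from the two methyl ethers.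

**11 ⇒ 10 ⇒ 9 ⇒ 7.** The O–allyl bond, the O–methyl bond and then the C5–O bond are cut. In 10 the hydroxyl chelated to the acetyl group is the only free one, which gives the future O1 its identity. The oxygen para to it (the future 6-OMe) is installed at the only unsubstituted ring position by Elbs persulfate oxidation of 7, and the new, non-chelated hydroxyl of 9 is methylated selectively.

**7 ⇒ 6 ⇒ 4 ⇒ 3 ⇒ 1.** One O–benzyl bond, the C3–O bond (Dakin transform, hydroxyl back to formyl), two O–benzyl bonds and the C–CHO bond are cut. Phloroacetophenone 1 already holds the ring A carbonyl and three of the five oxygens, and its two free ring positions are equivalent, so the formylation is regiochemically unambiguous. The formyl group places oxygen ortho to the chelated hydroxyl, where persulfate cannot. The forward sequence relies on the hydroxyl between the two carbonyl groups being the last to be alkylated.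

## Roads not taken

**Alternative 1: ring A from a squaric ester by Moore ring expansion.**
- Cut: the C8–C8a bond and the ring A carbons C5–C8.
- Key step: the 4-hydroxycyclobutenone A1, carrying a 3-aryl-4-pyranon-5-yl group, is heated. The four-membered ring opens to a dienylketene, which closes by 6π electrocyclisation onto pyranone C6 to give the 5,8-hydroquinone A2.
- Merits: it builds the awkward oxygen pattern of ring A in one thermal step, with 6-OMe and 7-O already differentiated, and avoids both aromatic oxidations of the chosen route. In step count for ring A it is the better plan on paper.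
- Weak points: the methyl and tert-butyl ethers are placed by the regiochemistry of addition to a mixed squaric ester. A 3-aryl-4-pyranone must be metalated at C5 although pyranones are ring-opened by organolithium reagents. Electrocyclisation onto the C5=C6 bond of a pyranone has little precedent compared with arenes and simple alkenes. A2 is an air-sensitive 5,8-hydroquinone that still needs acid to remove tert-butyl, with the isomerisation risk that acid carries.
- Comparison: the chosen plan is longer in ring A, but every step is a known reaction on a known substrate class.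

**Alternative 2: biomimetic oxidative 2,3-aryl shift of a flavanone.**
- Cut: the C3–C1' bond, with ring B returned to C2.
- Key step: the racemic flavanone A3, made from 10 and 13, is oxidised at C3 by PhI(OH)OTs (trivalent iodine) or Tl(NO3)3 (trivalent thallium). Ring B migrates from C2 to C3 and proton loss gives A4, which is identical with 19.
- Merits: it is two steps shorter than the chosen route, since it needs no allyl protection, epoxidation or deallylation. The free chelated hydroxyl of 10 fixes O1 automatically. In both respects it is better.
- Weak points: an electrophilic two-electron oxidant acts on a substrate with two very electron-rich alkoxyarenes. Dehydrogenation to the isomeric flavone is the standard side reaction, and ring contraction is a second one with trivalent thallium. The donor methoxy group of ring B is twisted by two ortho substituents, which lowers its migratory aptitude. Thallium salts are highly toxic.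
- Comparison: the chosen plan sets a redox-neutral Lewis-acid step against these risks, so no oxidant touches the assembled skeleton and no flavone can form. Alternative 2 is kept as the fallback for the key step.

**Alternative 3: ring B by cyclobutenone benzannulation on the chromone.**
- Cut: the C2'–C3' bond and the whole of ring B.
- Key step: the 4-(1-chromonylvinyl)-2,3-dimethoxycyclobutenone A5 opens thermally to a dienylketene, whose 6π electrocyclisation closes ring B and delivers A6 with the 3'-phenol free.
- Merits: the 3'-hydroxyl is differentiated from the 4'- and 5'-methyl ethers by construction, with no protecting group on ring B, and the regiochemistry of ring B is unambiguous.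
- Weak points: ring B is the easy half, since 12 is commercial with this pattern. The whole ring A chromone still has to be made by the same aromatic oxidations, and a 3-(1-metallovinyl)chromone and a squaric ester sequence come on top.
- Comparison: it matches the chosen plan only in the differentiation of the 3'-oxygen, which the chosen plan gets for one benzylation step, and it is clearly longer.

Key step: step 11

## Route

Assumption: 1, 12 and the simple reagents are commercial; all chiral intermediates are racemic, which is immaterial for the achiral target.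

Step 1
Reactants: 1 2',4',6'-trihydroxyacetophenone (phloroacetophenone)
Product: 3 3-acetyl-2,4,6-trihydroxybenzaldehyde, via iminium chloride 2 (not isolated)
Conditions: POCl3, DMF, EtOAc, 0 °C to rt; then H2O, 50 °C
Reagents that add atoms: N,N-dimethylformamide, CN(C)C=O; water, O
Why: Vilsmeier–Haack formylation; the chloroiminium ion attacks one of the two equivalent free positions of the phloroglucinol ring, the first formyl group deactivates the ring against a second, and water hydrolyses iminium salt 2 to the aldehyde.

Step 2
Reactants: 3 3-acetyl-2,4,6-trihydroxybenzaldehyde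
Product: 4 3-acetyl-4,6-bis(benzyloxy)-2-hydroxybenzaldehyde
Conditions: BnBr (2.1 equiv), K2CO3, DMF, rt
Reagents that add atoms: benzyl bromide, BrCc1ccccc1
Why: Williamson etherification; the two hydroxyls flanked by only one carbonyl group react first, while the hydroxyl between acetyl and formyl is the most hindered and stays chelated to both carbonyls.

Step 3
Reactants: 4 3-acetyl-4,6-bis(benzyloxy)-2-hydroxybenzaldehyde
Product: 6 1-[4,6-bis(benzyloxy)-2,3-dihydroxyphenyl]ethanone, via aryl formate 5 (not isolated)
Conditions: 30% H2O2, NaOH, THF/H2O, 0 °C, N2; then 1 M HCl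
Reagents that add atoms: hydrogen peroxide, OO
Why: Dakin oxidation; hydroperoxide adds to the formyl group ortho to the phenoxide, the aryl group migrates to oxygen and formate 5 is hydrolysed in the flask, while the hindered methyl ketone reacts far more slowly than the aldehyde.

Step 4
Reactants: 6 1-[4,6-bis(benzyloxy)-2,3-dihydroxyphenyl]ethanone
Product: 7 1-[3,4,6-tris(benzyloxy)-2-hydroxyphenyl]ethanone
Conditions: BnBr (1.05 equiv), K2CO3, acetone, reflux
Reagents that add atoms: benzyl bromide, BrCc1ccccc1
Why: Selective Williamson etherification; the 3-hydroxyl is not hydrogen-bonded and takes the single equivalent of benzyl bromide, whereas the 2-hydroxyl is chelated to the acetyl carbonyl, the usual selectivity of 2,3-dihydroxyacetophenones.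

Step 5
Reactants: 7 1-[3,4,6-tris(benzyloxy)-2-hydroxyphenyl]ethanone
Product: 9 1-[3,4,6-tris(benzyloxy)-2,5-dihydroxyphenyl]ethanone, via aryl sulfate 8 (not isolated)
Conditions: K2S2O8, aq NaOH, pyridine, 0 °C to rt; then HCl, 80 °C, N2
Reagents that add atoms: potassium peroxodisulfate, [K+].[K+].[O-]S(=O)(=O)OOS(=O)(=O)[O-]
Why: Elbs persulfate oxidation; the phenoxide attacks peroxodisulfate through its para carbon, the only unsubstituted ring position, to give sulfate 8, which is protected against further oxidation and is hydrolysed by acid to the hydroquinone; conversion should be modest and unreacted 7 recoverable.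

Step 6
Reactants: 9 1-[3,4,6-tris(benzyloxy)-2,5-dihydroxyphenyl]ethanone
Product: 10 1-[3,4,6-tris(benzyloxy)-2-hydroxy-5-methoxyphenyl]ethanone
Conditions: MeI (1.1 equiv), K2CO3, acetone, rt
Reagents that add atoms: iodomethane, CI
Why: Selective Williamson methylation; the new 5-hydroxyl is free of hydrogen bonding and is methylated, while the chelated 2-hydroxyl remains.

Step 7
Reactants: 10 1-[3,4,6-tris(benzyloxy)-2-hydroxy-5-methoxyphenyl]ethanone
Product: 11 1-[2-(allyloxy)-3,4,6-tris(benzyloxy)-5-methoxyphenyl]ethanone
Conditions: allyl bromide, K2CO3, DMF, 60 °C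
Reagents that add atoms: allyl bromide, C=CCBr
Why: Williamson allylation of the chelated phenol under forcing conditions; the allyl ether marks the oxygen that becomes O1 and can later be removed without touching the benzyl ethers.

Step 8
Reactants: 12 3-hydroxy-4,5-dimethoxybenzaldehyde
Product: 13 3-(benzyloxy)-4,5-dimethoxybenzaldehyde
Conditions: BnBr, K2CO3, DMF, rt
Reagents that add atoms: benzyl bromide, BrCc1ccccc1
Why: Williamson etherification of the single phenol.

Step 9
Reactants: 11 1-[2-(allyloxy)-3,4,6-tris(benzyloxy)-5-methoxyphenyl]ethanone; 13 3-(benzyloxy)-4,5-dimethoxybenzaldehyde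
Product: 14 (E)-1-[2-(allyloxy)-3,4,6-tris(benzyloxy)-5-methoxyphenyl]-3-[3-(benzyloxy)-4,5-dimethoxyphenyl]prop-2-en-1-one
Conditions: KOH, EtOH/THF, rt
Reagents that add atoms: none
Why: Claisen–Schmidt condensation of the methyl ketone with a non-enolisable aldehyde; dehydration of the aldol gives the conjugated E-alkene, and with every phenol capped no flavanone can form.

Step 10
Reactants: 14 (E)-chalcone
Product: 15 rac-trans-[2-(allyloxy)-3,4,6-tris(benzyloxy)-5-methoxyphenyl][(2R*,3S*)-3-(3-benzyloxy-4,5-dimethoxyphenyl)oxiran-2-yl]methanone
Conditions: 30% H2O2, NaOH, MeOH/THF, 0 °C to rt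
Reagents that add atoms: hydrogen peroxide, OO
Why: Weitz–Scheffer nucleophilic epoxidation; hydroperoxide adds in conjugate fashion and the freely rotating enolate closes to the more stable trans epoxide (racemic), while the isolated allyl double bond is inert to a nucleophilic oxidant.

Step 11
Reactants: 15 rac-trans-epoxy ketone
Product: 16 3-[2-(allyloxy)-3,4,6-tris(benzyloxy)-5-methoxyphenyl]-2-[3-(benzyloxy)-4,5-dimethoxyphenyl]-3-oxopropanal (racemic, enolisable)
Conditions: BF3·OEt2 (1.1 equiv), CH2Cl2, 0 °C, short time; aq NaHCO3 quench
Reagents that add atoms: none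
Why: BF3 coordinates the oxirane oxygen and the C–O bond at the carbon bearing ring B lengthens, because positive charge there is benzylic and is taken up by the para 4'-methoxy group, whereas charge at the other carbon would sit next to the carbonyl. The aroyl group then shifts 1,2 from the adjacent carbon to this centre through a bridged acyl transition state, which forms the future C3–C4 bond and turns the carbon it leaves into the aldehyde that becomes C2. The closest known reaction type is the BF3-promoted Meinwald-type rearrangement of 2'-alkoxychalcone epoxides to α-formyl deoxybenzoins, the classical acyl-shift entry to isoflavones. No ring is closed, and the one new stereocentre lies between two carbonyl groups and enolises, so 16 is racemic and its configuration is irrelevant. The step needs opening at the benzylic carbon and migration of acyl in preference to hydride; the first is secured by the electron-rich ring B and the second by the general preference for acyl migration in Lewis-acid-opened α,β-epoxy ketones. Low temperature, about one equivalent of BF3·OEt2 and a short reaction time keep the allyl and benzyl ethers ortho to the carbonyl intact, so that no phenol is released to attack the epoxide, and the bicarbonate quench avoids base-induced loss of the formyl group.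

Step 12
Reactants: 16 α-formyl deoxybenzoin
Product: 19 5,7,8-tris(benzyloxy)-3-[3-(benzyloxy)-4,5-dimethoxyphenyl]-6-methoxy-4H-chromen-4-one, via free phenol 17 (not isolated), via 2-hydroxyisoflavanone 18 (not isolated)
Conditions: Pd(PPh3)4 (5 mol %), TolSO2Na, THF/MeOH, rt; then 1 M HCl, 40 °C
Reagents that add atoms: none
Why: Tsuji–Trost-type deallylation; zerovalent palladium ionises the aryl allyl ether and the sulfinate captures the π-allyl unit, phenol 17 adds to the aldehyde to give hemiacetal 18, and acid-catalysed dehydration forms the pyranone; because the other ortho oxygen is still benzylated, ring C can close only through the oxygen next to C8.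

Step 13
Reactants: 19 tetra-O-benzyl isoflavone
Product: 20 5,7,8-trihydroxy-3-(3-hydroxy-4,5-dimethoxyphenyl)-6-methoxy-4H-chromen-4-one (5,7,8,3'-tetrahydroxy-6,4',5'-trimethoxyisoflavone)
Conditions: H2 (1 atm), 10% Pd/C, EtOAc/MeOH, rt; work-up under argon
Reagents that add atoms: none
Why: Catalytic hydrogenolysis of the four aryl benzyl ethers under neutral conditions, which leaves the methyl ethers untouched, causes no Wessely–Moser isomerisation and releases the oxidation-prone polyphenol only at the end; the chromone double bond is reduced much more slowly than benzyl ethers are cleaved.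

## Compound list

1 | 2',4',6'-trihydroxyacetophenone | CC(=O)c1c(O)cc(O)cc1O | starting material
2 | N-[(3-acetyl-2,4,6-trihydroxyphenyl)methylidene]-N-methylmethanaminium chloride | CC(=O)c1c(O)cc(O)c(C=[N+](C)C)c1O.[Cl-] | intermediate
3 | 3-acetyl-2,4,6-trihydroxybenzaldehyde | CC(=O)c1c(O)cc(O)c(C=O)c1O | intermediate
4 | 3-acetyl-4,6-bis(benzyloxy)-2-hydroxybenzaldehyde | CC(=O)c1c(OCc2ccccc2)cc(OCc2ccccc2)c(C=O)c1O | intermediate
5 | 3-acetyl-4,6-bis(benzyloxy)-2-hydroxyphenyl formate | CC(=O)c1c(OCc2ccccc2)cc(OCc2ccccc2)c(OC=O)c1O | intermediate
6 | 1-[4,6-bis(benzyloxy)-2,3-dihydroxyphenyl]ethanone | CC(=O)c1c(OCc2ccccc2)cc(OCc2ccccc2)c(O)c1O | intermediate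
7 | 1-[3,4,6-tris(benzyloxy)-2-hydroxyphenyl]ethanone | CC(=O)c1c(OCc2ccccc2)cc(OCc2ccccc2)c(OCc2ccccc2)c1O | intermediate
8 | potassium 3-acetyl-2,5,6-tris(benzyloxy)-4-hydroxyphenyl sulfate | CC(=O)c1c(OCc2ccccc2)c(OS(=O)(=O)[O-])c(OCc2ccccc2)c(OCc2ccccc2)c1O.[K+] | intermediate
9 | 1-[3,4,6-tris(benzyloxy)-2,5-dihydroxyphenyl]ethanone | CC(=O)c1c(OCc2ccccc2)c(O)c(OCc2ccccc2)c(OCc2ccccc2)c1O | intermediate
10 | 1-[3,4,6-tris(benzyloxy)-2-hydroxy-5-methoxyphenyl]ethanone | CC(=O)c1c(OCc2ccccc2)c(OC)c(OCc2ccccc2)c(OCc2ccccc2)c1O | intermediate
11 | 1-[2-(allyloxy)-3,4,6-tris(benzyloxy)-5-methoxyphenyl]ethanone | CC(=O)c1c(OCc2ccccc2)c(OC)c(OCc2ccccc2)c(OCc2ccccc2)c1OCC=C | intermediate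
12 | 3-hydroxy-4,5-dimethoxybenzaldehyde | COc1cc(C=O)cc(O)c1OC | starting material
13 | 3-(benzyloxy)-4,5-dimethoxybenzaldehyde | COc1cc(C=O)cc(OCc2ccccc2)c1OC | intermediate
14 | (E)-1-[2-(allyloxy)-3,4,6-tris(benzyloxy)-5-methoxyphenyl]-3-[3-(benzyloxy)-4,5-dimethoxyphenyl]prop-2-en-1-one | O=C(/C=C/c1cc(OC)c(OC)c(OCc2ccccc2)c1)c1c(OCc2ccccc2)c(OC)c(OCc2ccccc2)c(OCc2ccccc2)c1OCC=C | intermediate
15 | rac-trans-[2-(allyloxy)-3,4,6-tris(benzyloxy)-5-methoxyphenyl][(2R*,3S*)-3-(3-benzyloxy-4,5-dimethoxyphenyl)oxiran-2-yl]methanone (one enantiomer drawn) | O=C(c1c(OCc2ccccc2)c(OC)c(OCc2ccccc2)c(OCc2ccccc2)c1OCC=C)[C@H]1O[C@@H]1c1cc(OC)c(OC)c(OCc2ccccc2)c1 | intermediate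
16 | 3-[2-(allyloxy)-3,4,6-tris(benzyloxy)-5-methoxyphenyl]-2-[3-(benzyloxy)-4,5-dimethoxyphenyl]-3-oxopropanal (racemic, enolisable) | O=CC(C(=O)c1c(OCc2ccccc2)c(OC)c(OCc2ccccc2)c(OCc2ccccc2)c1OCC=C)c1cc(OC)c(OC)c(OCc2ccccc2)c1 | intermediate
17 | 2-[3-(benzyloxy)-4,5-dimethoxyphenyl]-3-oxo-3-[3,4,6-tris(benzyloxy)-2-hydroxy-5-methoxyphenyl]propanal (racemic) | O=CC(C(=O)c1c(OCc2ccccc2)c(OC)c(OCc2ccccc2)c(OCc2ccccc2)c1O)c1cc(OC)c(OC)c(OCc2ccccc2)c1 | intermediate
18 | 5,7,8-tris(benzyloxy)-3-[3-(benzyloxy)-4,5-dimethoxyphenyl]-2-hydroxy-6-methoxy-2,3-dihydro-4H-chromen-4-one (racemic diastereomer mixture) | COc1cc(C2C(O)Oc3c(OCc4ccccc4)c(OCc4ccccc4)c(OC)c(OCc4ccccc4)c3C2=O)cc(OCc2ccccc2)c1OC | intermediate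
19 | 5,7,8-tris(benzyloxy)-3-[3-(benzyloxy)-4,5-dimethoxyphenyl]-6-methoxy-4H-chromen-4-one | COc1cc(-c2coc3c(OCc4ccccc4)c(OCc4ccccc4)c(OC)c(OCc4ccccc4)c3c2=O)cc(OCc2ccccc2)c1OC | intermediate
20 | 5,7,8-trihydroxy-3-(3-hydroxy-4,5-dimethoxyphenyl)-6-methoxy-4H-chromen-4-one | COc1cc(-c2coc3c(O)c(O)c(OC)c(O)c3c2=O)cc(O)c1OC | target

## Step count and least certain steps

Total: 13 steps. Longest linear sequence: 12 steps from 1 (steps 1–7 and 9–13).

**Step 11 (key step).** The 4'-methoxy group of ring B is flanked by two ortho substituents and twisted, so it stabilises the benzylic cation less than a simple 4-methoxyphenyl would. Ionisation may then be slow enough for fluoride capture or opening at the other carbon to compete. BF3 chelated to the carbonyl may also cleave an ortho ether, which would release a phenol that attacks the epoxide. Finally, the formyl group may be lost on work-up.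
Fallback: set out from 10 and 13. Condense them (KOH, EtOH) to (E)-3-[3-(benzyloxy)-4,5-dimethoxyphenyl]-1-[3,4,6-tris(benzyloxy)-2-hydroxy-5-methoxyphenyl]prop-2-en-1-one F1. Cyclise it (NaOAc, EtOH, reflux) to racemic 5,7,8-tris(benzyloxy)-2-[3-(benzyloxy)-4,5-dimethoxyphenyl]-6-methoxy-2,3-dihydro-4H-chromen-4-one F2. Then carry out the oxidative 2,3-aryl shift with PhI(OH)OTs (trivalent iodine) in MeOH/HC(OMe)3, which rejoins the route at 19.

**Step 2.** Alkylation may not discriminate cleanly between the three chelatable hydroxyls, giving regioisomeric or over-benzylated ethers.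
Fallback: set out from 1. Benzylate first (BnBr, 2 equiv, K2CO3, DMF) to 1-[2,4-bis(benzyloxy)-6-hydroxyphenyl]ethanone F3, in which the single chelated hydroxyl is left by a well-known selectivity. Then formylate ortho to that hydroxyl through its magnesium phenoxide (MgCl2, Et3N, paraformaldehyde, MeCN, reflux), which rejoins the route at 4.

**Step 5.** The phenoxide of the lipophilic tribenzyl ether may be poorly soluble in aqueous alkali, so conversion may be low. Oxidative degradation may compete, and a benzyl ether ortho to the carbonyl may be lost during the acid hydrolysis of the sulfate.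
Fallback: set out from 7. Brominate the only free ring position (NBS, MeCN, 0 °C) to 1-[3,4,6-tris(benzyloxy)-5-bromo-2-hydroxyphenyl]ethanone F4. Replace bromide by methoxide in an Ullmann-type reaction (NaOMe, CuBr, DMF/MeOH, 100 °C), which bypasses 9 and rejoins the route at 10.

**Step 12.** The π-allyl palladium intermediate may transfer allyl to the enolised carbon of the β-ketoaldehyde instead of to the sulfinate. The basic phenoxide may also cause retro-Claisen loss of the formyl group before ring closure.
Fallback: set out from 16. Isomerise the allyl ether with [Ir(cod)(PMePh2)2]PF6 (activated with H2, THF, rt) to the enol ether 3-[3,4,6-tris(benzyloxy)-5-methoxy-2-((E)-prop-1-en-1-yloxy)phenyl]-2-[3-(benzyloxy)-4,5-dimethoxyphenyl]-3-oxopropanal F5. No electrophilic allyl species is formed in this way. Hydrolyse F5 with 1 M HCl in MeOH/THF, which releases 17 and closes and dehydrates it in the same acidic medium, rejoining the route at 19.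

**Step 13.** The C2=C3 bond may be over-reduced to the isoflavanone once the benzyl groups are gone, and the product may be oxidised by air to a quinone on the catalyst or during filtration.
Fallback: set out from 19. Cleave the benzyl ethers without hydrogen by BCl3 with pentamethylbenzene as cation scavenger (CH2Cl2, −78 °C), a Lewis-acid debenzylation that spares aryl methyl ethers at this temperature, and arrive directly at 20.

## Further compounds

F1 | step 11 | (E)-3-[3-(benzyloxy)-4,5-dimethoxyphenyl]-1-[3,4,6-tris(benzyloxy)-2-hydroxy-5-methoxyphenyl]prop-2-en-1-one | O=C(/C=C/c1cc(OC)c(OC)c(OCc2ccccc2)c1)c1c(OCc2ccccc2)c(OC)c(OCc2ccccc2)c(OCc2ccccc2)c1O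
F2 | step 11 | 5,7,8-tris(benzyloxy)-2-[3-(benzyloxy)-4,5-dimethoxyphenyl]-6-methoxy-2,3-dihydro-4H-chromen-4-one (racemic) | COc1cc(C2CC(=O)c3c(OCc4ccccc4)c(OC)c(OCc4ccccc4)c(OCc4ccccc4)c3O2)cc(OCc2ccccc2)c1OC
F3 | step 2 | 1-[2,4-bis(benzyloxy)-6-hydroxyphenyl]ethanone | CC(=O)c1c(O)cc(OCc2ccccc2)cc1OCc1ccccc1
F4 | step 5 | 1-[3,4,6-tris(benzyloxy)-5-bromo-2-hydroxyphenyl]ethanone | CC(=O)c1c(OCc2ccccc2)c(Br)c(OCc2ccccc2)c(OCc2ccccc2)c1O
F5 | step 12 | 3-[3,4,6-tris(benzyloxy)-5-methoxy-2-((E)-prop-1-en-1-yloxy)phenyl]-2-[3-(benzyloxy)-4,5-dimethoxyphenyl]-3-oxopropanal (racemic) | O=CC(C(=O)c1c(OCc2ccccc2)c(OC)c(OCc2ccccc2)c(OCc2ccccc2)c1O/C=C/C)c1cc(OC)c(OC)c(OCc2ccccc2)c1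
F0 | step 13 | none | none
A1 | alternative 1 | 3-[3-(benzyloxy)-4,5-dimethoxyphenyl]-5-(3-tert-butoxy-1-hydroxy-2-methoxy-4-oxocyclobut-2-en-1-yl)-4H-pyran-4-one (racemic) | COC1=C(OC(C)(C)C)C(=O)C1(O)c1cocc(-c2cc(OC)c(OC)c(OCc3ccccc3)c2)c1=O
A2 | alternative 1 | 3-(3-benzyloxy-4,5-dimethoxyphenyl)-7-tert-butoxy-5,8-dihydroxy-6-methoxy-4H-chromen-4-one | COc1cc(-c2coc3c(O)c(OC(C)(C)C)c(OC)c(O)c3c2=O)cc(OCc2ccccc2)c1OC
A3 | alternative 2 | 5,7,8-tris(benzyloxy)-2-[3-(benzyloxy)-4,5-dimethoxyphenyl]-6-methoxy-2,3-dihydro-4H-chromen-4-one (racemic) | COc1cc(C2CC(=O)c3c(OCc4ccccc4)c(OC)c(OCc4ccccc4)c(OCc4ccccc4)c3O2)cc(OCc2ccccc2)c1OC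
A4 | alternative 2 | 5,7,8-tris(benzyloxy)-3-(3-benzyloxy-4,5-dimethoxyphenyl)-6-methoxy-4H-chromen-4-one | COc1cc(-c2coc3c(OCc4ccccc4)c(OCc4ccccc4)c(OC)c(OCc4ccccc4)c3c2=O)cc(OCc2ccccc2)c1OC
A5 | alternative 3 | 5,7,8-tris(benzyloxy)-3-[1-(2,3-dimethoxy-4-oxocyclobut-2-en-1-yl)vinyl]-6-methoxy-4H-chromen-4-one (racemic) | C=C(C1C(OC)=C(OC)C1=O)c1coc2c(OCc3ccccc3)c(OCc3ccccc3)c(OC)c(OCc3ccccc3)c2c1=O
A6 | alternative 3 | 5,7,8-tris(benzyloxy)-3-(3-hydroxy-4,5-dimethoxyphenyl)-6-methoxy-4H-chromen-4-one | COc1cc(-c2coc3c(OCc4ccccc4)c(OCc4ccccc4)c(OC)c(OCc4ccccc4)c3c2=O)cc(O)c1OC
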